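Gas supply is set here against the catalyst cycle, to see which of the two holds back each flask. Partner passes from the held gas into solution and joins free catalyst as catalyst intermediate A. That takes up starting material to give catalyst intermediate B, which releases product and free catalyst, so each product costs one partner.

all flasks: solid substrate 0.30 M; gas 13 mM (held); free catalyst 15 mM; time 5.0 min
- blue: temperature 100 °C
- teal: temperature 70 °C
- green: temperature 40 °C

    partner + free catalyst ⇌ catalyst intermediate A (K1 = 210 M⁻¹, k1 = 13 M⁻¹ s⁻¹, Ea1 = 35.0 kJ mol⁻¹, ΔH1 = 20.0 kJ mol⁻¹)
    starting material + catalyst intermediate A → catalyst intermediate B (k2 = 4.2 M⁻¹ s⁻¹, Ea2 = 59.0 kJ mol⁻¹)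
    catalyst intermediate B → free catalyst + product (k3 = 5.9 s⁻¹, Ea3 = 74.0 kJ mol⁻¹)
    gas ⇌ partner, rate k4*(csat - [partner]) (k4 = 0.095 s⁻¹, csat = 13 mM)
    starting material ⇌ dormant form (K5 = 1.2, k5 = 0.0014 s⁻¹, Ea5 = 111 kJ mol⁻¹, ΔH5 = −79.0 kJ mol⁻¹)
    solid substrate ⇌ starting material, rate k6*(cs6 - [starting material]) while solid is left; crystals form when [starting material] > cs6 (cs6 = 0.14 M, k6 = 0.028 s⁻¹)
    (constants at 70 °C)

- solid, in amounts per volume of the solution: solid substrate
- at the start none of partner is dissolved
- constants are those at 70 °C; use the activation energies and enthalpies for any other temperature
- at the start none of the solid substrate is in solution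
- what has only dissolved of solid substrate counts as not reacted

- the flask with the highest amount of product, in percent of the solid substrate charged ("all alike" if they lie within 1.5 percentage points) (blue / teal / green / all alike)
- final product, as a percentage of the solid substrate charged, in blue
- final product, as a percentage of the solid substrate charged, in teal
- final product, as a percentage of the solid substrate charged, in green

The reckoning uses two allowances, each a fraction of the solid substrate charged. The gas allowance, what the gas can pass into partner-free solution within 5.0 min, is 124 %, with no temperature in it. The catalyst allowance rests on one time. In blue a catalyst needs 2.62 s per cycle. This turn time is the wait for partner at saturation, plus the wait for starting material at its solubility, stretched by catalyst intermediate A falling back, plus the release from catalyst intermediate B. It is 8.41 s in teal and 42.4 s in green.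

Catalyst charged times time, over turn time and substrate charged, gives catalyst allowances of 573 % in blue, 178 % in teal and 35.4 % in green. Control changes hands between green and teal, since the catalyst allowance is smaller than the gas allowance in green but larger in teal. Taking gas and cycle in series, reciprocals add, which gives 102 % for blue, more than the charge, so this estimate puts blue at about complete conversion. Teal gets 73.0 % and green 27.5 %. In this estimate the gas is the rate-limiting step in blue, with 82.3 % of the resistance, but the cycle is in green, with 77.8 %.

The forecast names blue, with 95 % (89 % to 99 %), teal 68 % (61 % to 75 %) and green 26 % (22 % to 30 %), holding that “only the hot flask nearly uses up the substrate within 5 minutes”.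

The simulation gives 98.6 % in blue, 72.1 % in teal and 25.8 % in green, so blue leads.

At 2.50 min partner stands at 16.4 % of saturation in blue and 77.2 % in green. The gas is then passing at 83.6 % of its full rate in blue and 22.8 % in green.

Now take blue with free catalyst cut to 60.0 % of its charge. The turn time contains no catalyst amount and stays 2.62 s, so the catalyst allowance falls to 344 %, and in series with the gas this gives 90.9 %. That flask gives 90.3 %.

(The numbers of this flask are made up; no experiment stands behind them.)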